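Reckon this flask from the rates of the two earlier runs.

| flask | left-handed substrate | right-handed substrate | partner | free catalyst | remark | time |
|---|---|---|---|---|---|---|
| gamma | 20 mM | 20 mM | 84 mM | 20 µM | run made earlier |  |
| beta | 20 mM | 20 mM | 130 mM | 20 µM | run made earlier |  |
| flask | 20 mM | 20 mM | 60.0 mM | 20 µM |  | 50 min |

- gamma (time / min: left-handed substrate / %, right-handed substrate / %, left-handed product / %): 4.00: 48.0, 49.1, 2.1; 12.0: 45.3, 47.0, 4.7; 20.0: 42.9, 45.5, 7.8; 30.0: 42.4, 44.1, 8.6; 50.0: 40.2, 44.4, 9.0; 60.0: 40.6, 44.0, 9.4
- beta (time / min: left-handed substrate / %, right-handed substrate / %, left-handed product / %): 10.0: 43.5, 45.5, 6.0; 20.0: 39.7, 44.3, 10.9; 30.0: 38.0, 43.3, 11.3; 40.0: 38.1, 42.0, 12.1; 50.0: 37.2, 42.0, 13.5; 60.0: 36.2, 41.6, 13.8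

(readings scatter by 0.5 percentage points)

- part of the left-handed substrate and right-handed substrate charged together that has reacted at 50 min
- excess of left-handed product over right-handed product in the product at 50 min
- excess of right-handed substrate over left-handed substrate among what is left of the two at 50 min

- free catalyst is single-handed; left-handed substrate and right-handed substrate are mirror images of each other, charged as a racemate, each of them at the stated concentration
- the numbers in the tables scatter by 0.5 percentage points (one standard deviation)
- an excess is the difference of the two amounts in percent of their sum
- an excess is below zero if the other one leads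

In the beta run the two substrates together convert 11.0% in the first 10.0 min, then 5.00% in the next stretch of that length and 2.70% in the third, so the rate falls to about half and then half again. The gamma run holds less partner but slows on much the same clock: it reaches 15.4% by 50.0 min, and 87.7% of that stood at 30.0 min. The beta run reaches 20.8%, and 89.9% of that stood at 30.0 min.

A rate that halves on a fixed clock adds up to its start rate times a fixed time, so with that clock held the end conversion rises with the start rate, and the two runs tie that to the partner charge. In the gamma run, substrate converted by 50.0 min per partner charged is 7.33%; call this the partner yield. The beta run gives 6.40%.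

Take the gamma value, whose partner charge lies nearer the flask's. My reckoning then puts the flask at 11.0% converted. The lead of right-handed over left-handed substrate, divided by conversion and pooled over both runs, gives a product excess of 24.9%, and so a substrate excess of 3.08%.

The forecast, holding that “The plateau is then set by partner.”, gives 11.5% (10.2% to 12.8%), above my conversion, with 25% (21% to 29%) and 3.3% (2.6% to 4.1%).

The flask gives 11.1% converted, 24.3% product excess and 3.02% substrate excess.

    free catalyst + left-handed substrate ⇌ catalyst intermediate A (K = 46.0 M⁻¹, k = 17000 M⁻¹ min⁻¹)
    free catalyst + right-handed substrate ⇌ catalyst intermediate B (K = 59.0 M⁻¹, k = 8900 M⁻¹ min⁻¹)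
    partner + catalyst intermediate A → free catalyst + left-handed product (k = 560 M⁻¹ min⁻¹)
    partner + catalyst intermediate B → free catalyst + right-handed product (k = 260 M⁻¹ min⁻¹)
    partner + free catalyst → spent catalyst (k = 0.470 M⁻¹ min⁻¹)
    partner ⇌ dormant form (K = 0.210, k = 0.00750 min⁻¹)
    partner → decomposed reagent (k = 0.0530 min⁻¹)

The flask's partner yield is 7.40%, against 7.33% in the gamma run. Scale the gamma partner yield by catalyst charge for the neighbour flask with 0.012 mM of free catalyst: it gives 6.60%, and that flask converts 6.89%. In the flask the left-handed product leads because catalyst intermediate B returns to free catalyst and right-handed substrate. The same run without that return gives a product excess of −83.7%, with the right-handed product ahead, against 24.3% with it.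

Readings and results were generated by integration with made-up constants.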